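**Plan**

- Locants follow the target: seven-membered ring C1(OAng)–C2H2–C3(CH3)=C4H–C5(=O)–C6(CH3)–C7H, five-membered ring C6–C7–C8(OH)(iPr)–C9H2–C10(OAng). α is the face of the C6 methyl, β the face of H7.
- Retrosynthesis: cut the two angelate C–O bonds, then the C3=C4 unsaturation, then C4–C5 and C3–C4 together. C4 is a lone CH between the C5 carbonyl and C3, and C6 is quaternary, so excising C4 leaves a trans-fused bicyclo[4.3.0]nonan-5-one (hydrindanone) whose homologue can enolise only toward the inserted carbon.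
- Further cuts: C8–isopropyl, C2=C3 (metathesis), C1–vinyl, C5–C6 (aldol) and C7–vinyl (conjugate addition), back to (R)-4-silyloxycyclopentenone.
- Forward: the cyclopentane comes from the enone, the six-membered ring closes by ring-closing metathesis, and one-carbon insertion enlarges it to the seven-membered ring.
- Stereochemistry: the C8 silyloxy group of the enantiopure enone directs vinyl to C7 (trans); the aldol sets C6 trans to vinyl (trans ring fusion); C1 comes from Felkin–Anh addition; C10 and C8 come from additions to ring ketones on the face away from the angular methyl; C3 is transient.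

Key step: step 15

Assumption: (R)-4-(tert-butyldimethylsilyloxy)cyclopent-2-en-1-one is bought as the single enantiomer; bicyclic compounds are named with the target locants and the α/β convention above.

**Route**

Step 1
Reactants: 1 (R)-4-(tert-butyldimethylsilyloxy)cyclopent-2-en-1-one
Product: 2 (R)-4-(tert-butyldimethylsilyloxy)-2-iodocyclopent-2-en-1-one
Conditions: I2, pyridine/CH2Cl2, 0 °C → rt
Reagents that add atoms: iodine, II
Why: Pyridine adds to the enone β-carbon, the enolate is iodinated and pyridine is expelled (α-iodination of a cyclic enone by addition–elimination), which leaves the C8 stereocentre untouched.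

Step 2
Reactants: 2 (R)-4-(tert-butyldimethylsilyloxy)-2-iodocyclopent-2-en-1-one; 3 tetramethylstannane
Product: 4 (R)-4-(tert-butyldimethylsilyloxy)-2-methylcyclopent-2-en-1-one
Conditions: Pd2(dba)3 (cat.), AsPh3, CuI, NMP, 60 °C
Reagents that add atoms: tetramethylstannane (3), C[Sn](C)(C)C
Why: Stille cross-coupling of the α-iodoenone with tetramethyltin runs under neutral conditions, so the base-sensitive γ-silyloxy enone should survive without β-elimination.

Step 3
Reactants: 4 (R)-4-(tert-butyldimethylsilyloxy)-2-methylcyclopent-2-en-1-one; 5 vinylmagnesium bromide; 6 methacrolein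
Product: 8 (2S,3R,4R)-4-(tert-butyldimethylsilyloxy)-2-(1-hydroxy-2-methylallyl)-2-methyl-3-vinylcyclopentan-1-one (both carbinol epimers), via magnesium enolate 7 (not isolated)
Conditions: CH2=CHMgBr, CuBr·SMe2 (cat.), THF, −78 → −40 °C; then methacrolein, −78 °C; aq. NH4Cl
Reagents that add atoms: vinylmagnesium bromide (5), C=C[Mg]Br; methacrolein (6), C=C(C)C=O
Why: Copper-catalysed conjugate addition places vinyl on C7 anti to the C8 silyloxy group, and the regiodefined enolate 7 then adds to methacrolein at C6 anti to the new vinyl group (three-component conjugate addition–aldol coupling), so that C6 and C7 carry the future ring bonds trans while the carbinol centre is erased in step 4.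

Step 4
Reactants: 8 aldol adduct
Product: 9 (2R,3R,4R)-4-(tert-butyldimethylsilyloxy)-2-methacryloyl-2-methyl-3-vinylcyclopentan-1-one
Conditions: Dess–Martin periodinane, NaHCO3, CH2Cl2, 0 °C → rt
Reagents that add atoms: none
Why: Dess–Martin oxidation of the β-hydroxy ketone under buffered, non-basic conditions should give the non-enolisable 1,3-diketone without retro-aldol cleavage.

Step 5
Reactants: 9 vinyl diketone
Product: 10 (2R,3R,4R)-4-(tert-butyldimethylsilyloxy)-3-formyl-2-methacryloyl-2-methylcyclopentan-1-one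
Conditions: O3, CH2Cl2, −78 °C (Sudan Red 7B end point); then PPh3, −78 °C → rt; used crude
Reagents that add atoms: ozone, [O-][O+]=O
Why: Electrophilic ozone cleaves the isolated vinyl group much faster than the electron-poor, ketone-conjugated methacryloyl alkene (chemoselective ozonolysis with reductive work-up).

Step 6
Reactants: 10 aldehyde; 5 vinylmagnesium bromide
Product: 11 (2R,3S,4R)-4-(tert-butyldimethylsilyloxy)-3-[(S)-1-hydroxyallyl]-2-methacryloyl-2-methylcyclopentan-1-one
Conditions: CH2=CHMgBr (1.1 equiv), THF, −78 °C; aq. NH4Cl at −78 °C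
Reagents that add atoms: vinylmagnesium bromide (5), C=C[Mg]Br
Why: The aldehyde is far more electrophilic than the two ketones on quaternary C6, and Felkin–Anh addition of the Grignard reagent anti to C6 (C8 as the medium group) should give the C1 configuration of the target.

Step 7
Reactants: 11 allylic alcohol
Product: 12 8β-(tert-butyldimethylsilyloxy)-1β-hydroxy-3,6α-dimethyl-7βH-bicyclo[4.3.0]non-2-ene-5,10-dione
Conditions: Grubbs second-generation catalyst (5 mol %), CH2Cl2, 40 °C
Reagents that add atoms: none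
Why: Ring-closing metathesis between the carbinol vinyl group and the methacryloyl alkene closes the six-membered enone ring (C2=C3) across the trans-disposed C6 and C7 substituents with loss of ethylene and without touching a stereocentre.

Step 8
Reactants: 12 ene-dione
Product: 13 8β-(tert-butyldimethylsilyloxy)-1β,10α-dihydroxy-3,6α-dimethyl-7βH-bicyclo[4.3.0]non-2-en-5-one
Conditions: NaBH4, MeOH/CH2Cl2, −78 → −40 °C
Reagents that add atoms: none
Why: The saturated cyclopentanone is reduced in preference to the hindered conjugated C5 carbonyl, and hydride attacks C10 from the β face opposite the angular methyl, as in borohydride reductions of angular-methyl trans-hydrindan-1-ones (17-oxo steroid type), giving the 10α-alcohol.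

Step 9
Reactants: 13 diol
Product: 14 8β-(tert-butyldimethylsilyloxy)-3,6α-dimethyl-1β,10α-bis(triisopropylsilyloxy)-7βH-bicyclo[4.3.0]non-2-en-5-one
Conditions: TIPSOTf, 2,6-lutidine, CH2Cl2, 0 °C → rt
Reagents that add atoms: triisopropylsilyl trifluoromethanesulfonate, CC(C)[Si](OS(=O)(=O)C(F)(F)F)(C(C)C)C(C)C
Why: The silyl triflate with 2,6-lutidine silylates both secondary alcohols, including the neopentyl-type C10 hydroxyl, and TIPS is chosen to outlast the C8 TBS ether in step 11.

Step 10
Reactants: 14 enone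
Product: 16 8β-(tert-butyldimethylsilyloxy)-3β,6α-dimethyl-1β,10α-bis(triisopropylsilyloxy)-7βH-bicyclo[4.3.0]nonan-5-one (C3 methyl equatorial), via C3-epimer mixture 15 (not isolated)
Conditions: H2 (1 atm), 10% Pd/C, EtOAc, rt; filter; then NaOMe (cat.), MeOH, rt
Reagents that add atoms: none
Why: Heterogeneous hydrogenation saturates C2=C3 and catalytic methoxide then equilibrates the only enolisable centre, C3, to the equatorial methyl epimer (the axial one would be syn-diaxial to the C6 methyl), a centre that is removed again in step 16.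

Step 11
Reactants: 16 hydrindanone
Product: 17 8β-hydroxy-3β,6α-dimethyl-1β,10α-bis(triisopropylsilyloxy)-7βH-bicyclo[4.3.0]nonan-5-one
Conditions: CSA (cat.), MeOH/CH2Cl2, 0 °C
Reagents that add atoms: none
Why: Acid-catalysed methanolysis should remove the secondary TBS ether at C8 much faster than the two bulkier TIPS ethers (graded silyl ether lability).

Step 12
Reactants: 17 alcohol
Product: 18 3β,6α-dimethyl-1β,10α-bis(triisopropylsilyloxy)-7βH-bicyclo[4.3.0]nonane-5,8-dione
Conditions: Dess–Martin periodinane, NaHCO3, CH2Cl2, 0 °C → rt; used crude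
Reagents that add atoms: none
Why: Buffered Dess–Martin oxidation gives the C8 ketone under neutral conditions, which should avoid epimerisation of the adjacent ring-fusion carbon C7 and elimination of the β-silyloxy groups.

Step 13
Reactants: 18 dione; 19 isopropylmagnesium chloride
Product: 20 8α-hydroxy-8β-isopropyl-3β,6α-dimethyl-1β,10α-bis(triisopropylsilyloxy)-7βH-bicyclo[4.3.0]nonan-5-one
Conditions: i-PrMgCl, CeCl3 (dried), THF, −78 °C
Reagents that add atoms: isopropylmagnesium chloride (19), CC(C)[Mg]Cl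
Why: The weakly basic organocerium reagent adds to the C8 carbonyl rather than enolising it, the C5 carbonyl between quaternary C6 and tertiary C3 is too hindered to compete, and attack from the β face (that of H7, away from the angular methyl and the C7–C1 bond) sets the 8α-hydroxy-8β-isopropyl centre.

Step 14
Reactants: 20 tertiary alcohol
Product: 21 8β-isopropyl-3β,6α-dimethyl-8α-(triethylsilyloxy)-1β,10α-bis(triisopropylsilyloxy)-7βH-bicyclo[4.3.0]nonan-5-one
Conditions: TESOTf, 2,6-lutidine, CH2Cl2, 0 °C → rt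
Reagents that add atoms: triethylsilyl trifluoromethanesulfonate, CC[Si](CC)(CC)OS(=O)(=O)C(F)(F)F
Why: Silylation with the silyl triflate caps the tertiary alcohol so that it can neither ionise nor be alkylated under the Lewis acid and diazoalkane of the next step.

Step 15
Reactants: 21 protected hydrindan-5-one; 22 trimethylsilyldiazomethane
Product: 24 8β-isopropyl-3β,6α-dimethyl-8α-(triethylsilyloxy)-1β,10α-bis(triisopropylsilyloxy)-7βH-bicyclo[5.3.0]decan-5-one, via α-silyl ketone 23 (not isolated)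
Conditions: TMSCHN2, BF3·OEt2, CH2Cl2, −78 → −30 °C; then K2CO3, MeOH, 0 °C
Reagents that add atoms: trimethylsilyldiazomethane (22), C[Si](C)(C)C=[N+]=[N-]
Why: The BF3-activated C5 carbonyl is attacked by the diazo carbon on the β face, away from the axial C6 methyl, to give a β-oxido diazonium betaine, which loses N2 with 1,2-shift of the C3–C5 bond onto the new carbon C4 (new C4–C5 and C3–C4 bonds) to give α-silyl ketone 23, whose C–Si bond is then replaced by C–H with mild base. The closest known reaction type is the Lewis acid-promoted homologation of cyclic ketones with trimethylsilyldiazomethane, a Tiffeneau–Demjanov-type one-carbon ring expansion. No ring is closed by cyclisation: the six-membered ring C1–C2–C3–C5–C6–C7 is enlarged to the seven-membered ring by insertion, and the trans fusion is untouched. No stereocentre is created in 24, since C4 becomes CH2 and C3 migrates with retention. The step needs migration of tertiary C3 rather than quaternary C6 and a single insertion; the bulky Me3Si group of the betaine avoids quaternary C6 and so places the diazonium group anti to C3, and the product carbonyl, flanked by C6 and a silylated carbon, should not react again.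

Step 16
Reactants: 24 cycloheptanone
Product: 26 8β-isopropyl-3,6α-dimethyl-8α-(triethylsilyloxy)-1β,10α-bis(triisopropylsilyloxy)-7βH-bicyclo[5.3.0]dec-3-en-5-one, via silyl enol ether 25 (not isolated)
Conditions: LDA, TMSCl, THF, −78 °C; then Pd(OAc)2, MeCN, rt
Reagents that add atoms: none
Why: Enolisation can only occur at C4 because C6 is quaternary, and the derived silyl enol ether 25 undergoes Saegusa–Ito oxidation (palladium enolate, β-hydride elimination of H3) to the C3=C4 enone.

Step 17
Reactants: 26 protected enone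
Product: 27 1β,8α,10α-trihydroxy-8β-isopropyl-3,6α-dimethyl-7βH-bicyclo[5.3.0]dec-3-en-5-one
Conditions: 48% aq. HF, MeCN, 0 °C → rt
Reagents that add atoms: none
Why: Acidic fluoride cleaves the two TIPS ethers and the tertiary TES ether (global desilylation) without exposing the β-hydroxy ketone at C10/C5 to base, so retro-aldol opening should be avoided.

Step 18
Reactants: 27 triol; 28 angelic acid
Product: 29 CNP0183628.1
Conditions: angelic acid, 2,4,6-trichlorobenzoyl chloride, Et3N, toluene, rt; then 27, 80 °C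
Reagents that add atoms: angelic acid (28), C/C=C(/C)C(=O)O
Why: Acylation with the preformed mixed anhydride of angelic and 2,4,6-trichlorobenzoic acid (Yamaguchi-type esterification without a nucleophilic catalyst) should transfer the angeloyl group to both secondary alcohols without Z→E isomerisation to the tiglate, while the hindered tertiary C8 hydroxyl stays free.

**Compound list**

1 | (R)-4-(tert-butyldimethylsilyloxy)cyclopent-2-en-1-one | O=C1C[C@@H](O[Si](C)(C)C(C)(C)C)C=C1 | starting material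
2 | (R)-4-(tert-butyldimethylsilyloxy)-2-iodocyclopent-2-en-1-one | O=C1C[C@@H](O[Si](C)(C)C(C)(C)C)C=C1I | intermediate
3 | tetramethylstannane | C[Sn](C)(C)C | starting material
4 | (R)-4-(tert-butyldimethylsilyloxy)-2-methylcyclopent-2-en-1-one | O=C1C[C@@H](O[Si](C)(C)C(C)(C)C)C=C1C | intermediate
5 | vinylmagnesium bromide | C=C[Mg]Br | starting material
6 | methacrolein | C=C(C)C=O | starting material
7 | bromomagnesium enolate of (3R,4R)-4-(tert-butyldimethylsilyloxy)-2-methyl-3-vinylcyclopentanone (vinyl trans to OTBS) | CC1=C(O[Mg]Br)C[C@@H](O[Si](C)(C)C(C)(C)C)[C@@H]1C=C | intermediate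
8 | (2S,3R,4R)-4-(tert-butyldimethylsilyloxy)-2-(1-hydroxy-2-methylallyl)-2-methyl-3-vinylcyclopentan-1-one (both carbinol epimers) | C=C(C)C(O)[C@]1(C)[C@@H](C=C)[C@H](O[Si](C)(C)C(C)(C)C)CC1=O | intermediate
9 | (2R,3R,4R)-4-(tert-butyldimethylsilyloxy)-2-methacryloyl-2-methyl-3-vinylcyclopentan-1-one | C=C(C)C(=O)[C@]1(C)[C@@H](C=C)[C@H](O[Si](C)(C)C(C)(C)C)CC1=O | intermediate
10 | (2R,3R,4R)-4-(tert-butyldimethylsilyloxy)-3-formyl-2-methacryloyl-2-methylcyclopentan-1-one | C=C(C)C(=O)[C@]1(C)[C@@H](C=O)[C@H](O[Si](C)(C)C(C)(C)C)CC1=O | intermediate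
11 | (2R,3S,4R)-4-(tert-butyldimethylsilyloxy)-3-[(S)-1-hydroxyallyl]-2-methacryloyl-2-methylcyclopentan-1-one | C=C(C)C(=O)[C@]1(C)[C@@H]([C@@H](O)C=C)[C@H](O[Si](C)(C)C(C)(C)C)CC1=O | intermediate
12 | 8β-(tert-butyldimethylsilyloxy)-1β-hydroxy-3,6α-dimethyl-7βH-bicyclo[4.3.0]non-2-ene-5,10-dione | O[C@H]1C=C(C)C(=O)[C@]2(C)[C@@H]1[C@H](O[Si](C)(C)C(C)(C)C)CC2=O | intermediate
13 | 8β-(tert-butyldimethylsilyloxy)-1β,10α-dihydroxy-3,6α-dimethyl-7βH-bicyclo[4.3.0]non-2-en-5-one | O[C@H]1C=C(C)C(=O)[C@]2(C)[C@@H]1[C@H](O[Si](C)(C)C(C)(C)C)C[C@H]2O | intermediate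
14 | 8β-(tert-butyldimethylsilyloxy)-3,6α-dimethyl-1β,10α-bis(triisopropylsilyloxy)-7βH-bicyclo[4.3.0]non-2-en-5-one | CC(C)[Si](C(C)C)(C(C)C)O[C@H]1C=C(C)C(=O)[C@]2(C)[C@@H]1[C@H](O[Si](C)(C)C(C)(C)C)C[C@H]2O[Si](C(C)C)(C(C)C)C(C)C | intermediate
15 | C3-epimer mixture of 8β-(tert-butyldimethylsilyloxy)-3,6α-dimethyl-1β,10α-bis(triisopropylsilyloxy)-7βH-bicyclo[4.3.0]nonan-5-one (C3 undefined) | CC(C)[Si](C(C)C)(C(C)C)O[C@H]1CC(C)C(=O)[C@]2(C)[C@@H]1[C@H](O[Si](C)(C)C(C)(C)C)C[C@H]2O[Si](C(C)C)(C(C)C)C(C)C | intermediate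
16 | 8β-(tert-butyldimethylsilyloxy)-3β,6α-dimethyl-1β,10α-bis(triisopropylsilyloxy)-7βH-bicyclo[4.3.0]nonan-5-one | CC(C)[Si](C(C)C)(C(C)C)O[C@H]1C[C@@H](C)C(=O)[C@]2(C)[C@@H]1[C@H](O[Si](C)(C)C(C)(C)C)C[C@H]2O[Si](C(C)C)(C(C)C)C(C)C | intermediate
17 | 8β-hydroxy-3β,6α-dimethyl-1β,10α-bis(triisopropylsilyloxy)-7βH-bicyclo[4.3.0]nonan-5-one | CC(C)[Si](C(C)C)(C(C)C)O[C@H]1C[C@@H](C)C(=O)[C@]2(C)[C@@H]1[C@H](O)C[C@H]2O[Si](C(C)C)(C(C)C)C(C)C | intermediate
18 | 3β,6α-dimethyl-1β,10α-bis(triisopropylsilyloxy)-7βH-bicyclo[4.3.0]nonane-5,8-dione | CC(C)[Si](C(C)C)(C(C)C)O[C@H]1C[C@@H](C)C(=O)[C@]2(C)[C@@H]1C(=O)C[C@H]2O[Si](C(C)C)(C(C)C)C(C)C | intermediate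
19 | isopropylmagnesium chloride | CC(C)[Mg]Cl | starting material
20 | 8α-hydroxy-8β-isopropyl-3β,6α-dimethyl-1β,10α-bis(triisopropylsilyloxy)-7βH-bicyclo[4.3.0]nonan-5-one | CC(C)[Si](C(C)C)(C(C)C)O[C@H]1C[C@@H](C)C(=O)[C@]2(C)[C@@H]1[C@](O)(C(C)C)C[C@H]2O[Si](C(C)C)(C(C)C)C(C)C | intermediate
21 | 8β-isopropyl-3β,6α-dimethyl-8α-(triethylsilyloxy)-1β,10α-bis(triisopropylsilyloxy)-7βH-bicyclo[4.3.0]nonan-5-one | CC(C)[Si](C(C)C)(C(C)C)O[C@H]1C[C@@H](C)C(=O)[C@]2(C)[C@@H]1[C@](O[Si](CC)(CC)CC)(C(C)C)C[C@H]2O[Si](C(C)C)(C(C)C)C(C)C | intermediate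
22 | trimethylsilyldiazomethane | C[Si](C)(C)C=[N+]=[N-] | starting material
23 | 8β-isopropyl-3β,6α-dimethyl-8α-(triethylsilyloxy)-1β,10α-bis(triisopropylsilyloxy)-4-(trimethylsilyl)-7βH-bicyclo[5.3.0]decan-5-one (C4 undefined) | CC(C)[Si](C(C)C)(C(C)C)O[C@H]1C[C@@H](C)C([Si](C)(C)C)C(=O)[C@]2(C)[C@@H]1[C@](O[Si](CC)(CC)CC)(C(C)C)C[C@H]2O[Si](C(C)C)(C(C)C)C(C)C | intermediate
24 | 8β-isopropyl-3β,6α-dimethyl-8α-(triethylsilyloxy)-1β,10α-bis(triisopropylsilyloxy)-7βH-bicyclo[5.3.0]decan-5-one | CC(C)[Si](C(C)C)(C(C)C)O[C@H]1C[C@@H](C)CC(=O)[C@]2(C)[C@@H]1[C@](O[Si](CC)(CC)CC)(C(C)C)C[C@H]2O[Si](C(C)C)(C(C)C)C(C)C | intermediate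
25 | 8β-isopropyl-3β,6α-dimethyl-8α-(triethylsilyloxy)-1β,10α-bis(triisopropylsilyloxy)-5-(trimethylsilyloxy)-7βH-bicyclo[5.3.0]dec-4-ene | CC(C)[Si](C(C)C)(C(C)C)O[C@H]1C[C@@H](C)C=C(O[Si](C)(C)C)[C@]2(C)[C@@H]1[C@](O[Si](CC)(CC)CC)(C(C)C)C[C@H]2O[Si](C(C)C)(C(C)C)C(C)C | intermediate
26 | 8β-isopropyl-3,6α-dimethyl-8α-(triethylsilyloxy)-1β,10α-bis(triisopropylsilyloxy)-7βH-bicyclo[5.3.0]dec-3-en-5-one | CC(C)[Si](C(C)C)(C(C)C)O[C@H]1CC(C)=CC(=O)[C@]2(C)[C@@H]1[C@](O[Si](CC)(CC)CC)(C(C)C)C[C@H]2O[Si](C(C)C)(C(C)C)C(C)C | intermediate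
27 | 1β,8α,10α-trihydroxy-8β-isopropyl-3,6α-dimethyl-7βH-bicyclo[5.3.0]dec-3-en-5-one | O[C@H]1CC(C)=CC(=O)[C@]2(C)[C@@H]1[C@](O)(C(C)C)C[C@H]2O | intermediate
28 | angelic acid, (Z)-2-methylbut-2-enoic acid | C/C=C(/C)C(=O)O | starting material
29 | CNP0183628.1, (1S,6R,7S,8R,10R)-1β,10α-bis(angeloyloxy)-8α-hydroxy-8β-isopropyl-3,6α-dimethyl-7βH-bicyclo[5.3.0]dec-3-en-5-one | C/C=C(/C)C(=O)O[C@H]1CC(C)=CC(=O)[C@]2(C)[C@@H]1[C@](O)(C(C)C)C[C@H]2OC(=O)/C(C)=C\C | target

**Step count and risks**

Total steps: 18. Longest linear sequence: 18 steps (1 → 29).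

Steps most likely to fail:

Step 15. The diazoalkane may add only slowly to a carbonyl flanked by a quaternary and a tertiary carbon, and the betaine may collapse to the spiro-epoxide or shift C6 instead of C3. The fallback replaces diazoalkane insertion by cyclopropanation and oxidative fragmentation, and forms the same C4–C5 and C3–C4 bonds. It sets out from 21, which is converted with TMSOTf/Et3N into the trimethylsilyl enol ether F1 (C3=C5, the only enolisable direction). Cyclopropanation with Et2Zn/CH2I2 gives the siloxycyclopropane F2, in which the new CH2 (C4) bridges C3 and C5. FeCl3 in DMF opens it by alkoxy-radical β-scission of the C3–C5 bond with chlorine transfer to the tertiary C3 radical, giving the β-chloro ketone F3. NaOAc in MeOH then eliminates HCl, and the route is rejoined at enone 26, so steps 15 and 16 are both replaced.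

Step 13. The organometallic reagent may enolise the C8 ketone (epimerisation at C7 to the cis-fused ketone, or β-elimination of silanol) or reduce it by β-hydride transfer instead of adding. The fallback builds the tertiary centre with an sp2 nucleophile that has no transferable β-hydrogen and adds a reduction afterwards. It sets out from 18, which with isopropenylmagnesium bromide/CeCl3 at −78 °C gives the isopropenyl carbinol F4. Hydrogenation of its alkene (H2, PtO2, EtOAc) rejoins the route at 20.

Step 6. Facial selectivity at C1 may be poor, since only acyclic Felkin–Anh control is available. The fallback sets C1 by reagent control instead. It sets out from aldehyde 10, which is treated with ethynylmagnesium bromide at −78 °C to give the epimeric propargylic alcohols F5. Dess–Martin oxidation gives the ynone F6, and Midland reduction with (R)-Alpine-Borane, which reduces only the ynone carbonyl, should give the (R)-propargylic alcohol F7 (same spatial arrangement at C1 as in 11). Lindlar semi-hydrogenation, which leaves the conjugated methacryloyl alkene alone, rejoins the route at 11.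

**Further compounds**

F1 | step 15 | 8β-isopropyl-3,6α-dimethyl-8α-(triethylsilyloxy)-1β,10α-bis(triisopropylsilyloxy)-5-(trimethylsilyloxy)-7βH-bicyclo[4.3.0]non-3(5)-ene (C3=C5 silyl enol ether) | CC(C)[Si](C(C)C)(C(C)C)O[C@H]1CC(C)=C(O[Si](C)(C)C)[C@]2(C)[C@@H]1[C@](O[Si](CC)(CC)CC)(C(C)C)C[C@H]2O[Si](C(C)C)(C(C)C)C(C)C
F2 | step 15 | siloxycyclopropane from F1 with CH2 (C4) bridging C3 and C5 (cyclopropane face undefined; both converge) | CC(C)[Si](C(C)C)(C(C)C)O[C@H]1CC3(C)CC3(O[Si](C)(C)C)[C@]2(C)[C@@H]1[C@](O[Si](CC)(CC)CC)(C(C)C)C[C@H]2O[Si](C(C)C)(C(C)C)C(C)C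
F3 | step 15 | 3-chloro-8β-isopropyl-3,6α-dimethyl-8α-(triethylsilyloxy)-1β,10α-bis(triisopropylsilyloxy)-7βH-bicyclo[5.3.0]decan-5-one (C3 undefined) | CC(C)[Si](C(C)C)(C(C)C)O[C@H]1CC(C)(Cl)CC(=O)[C@]2(C)[C@@H]1[C@](O[Si](CC)(CC)CC)(C(C)C)C[C@H]2O[Si](C(C)C)(C(C)C)C(C)C
F4 | step 13 | 8α-hydroxy-8β-isopropenyl-3β,6α-dimethyl-1β,10α-bis(triisopropylsilyloxy)-7βH-bicyclo[4.3.0]nonan-5-one | CC(C)[Si](C(C)C)(C(C)C)O[C@H]1C[C@@H](C)C(=O)[C@]2(C)[C@@H]1[C@](O)(C(C)=C)C[C@H]2O[Si](C(C)C)(C(C)C)C(C)C
F5 | step 6 | (2R,3S,4R)-4-(tert-butyldimethylsilyloxy)-3-(1-hydroxyprop-2-ynyl)-2-methacryloyl-2-methylcyclopentan-1-one (both carbinol epimers) | C=C(C)C(=O)[C@]1(C)[C@@H](C(O)C#C)[C@H](O[Si](C)(C)C(C)(C)C)CC1=O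
F6 | step 6 | (2R,3R,4R)-4-(tert-butyldimethylsilyloxy)-2-methacryloyl-2-methyl-3-propioloylcyclopentan-1-one | C=C(C)C(=O)[C@]1(C)[C@@H](C(=O)C#C)[C@H](O[Si](C)(C)C(C)(C)C)CC1=O
F7 | step 6 | (2R,3S,4R)-4-(tert-butyldimethylsilyloxy)-3-[(R)-1-hydroxyprop-2-ynyl]-2-methacryloyl-2-methylcyclopentan-1-one | C=C(C)C(=O)[C@]1(C)[C@@H]([C@@H](O)C#C)[C@H](O[Si](C)(C)C(C)(C)C)CC1=O
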